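## Retrosynthetic overview

- The target is reached by one final hydrogenolysis of a fully benzyl-protected precursor (five benzyl ethers and one benzyl carbonate on O3) that already carries the 7-O-galloyl ester.
- Ring C of that precursor is opened across C4–C3 and O1–C2 into an ortho-quinone methide of ring A (C4 as exocyclic methylene, O1 as carbonyl) and an (E)-enol carbonate C3=C2 bearing ring B on C2. The forward reaction is a catalytic asymmetric oxa-[4+2] cycloaddition that sets both stereocentres.
- Enabling feature: O1 on C8a is ortho to the benzylic carbon C4, so O1=C8a–C4a=C4 is a 1-oxadiene. O5 is the second ortho oxygen, so the two free hydroxyls of the precursor are equivalent and O7 (para to C4a) is the only site for the gallate. The 4'-oxygen of ring B, para to C2, polarises C2=C3 so that C3 bonds to C4.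
- The quinone methide comes from a benzyl alcohol made from 2,4,6-trihydroxybenzaldehyde (para-hydroxyl acylated selectively; the formyl carbon becomes C4). The enol carbonate comes from 3,4-bis(benzyloxy)benzaldehyde via alkyne, (E)-alkenyltrifluoroborate and (E)-enol acetate, with the E geometry carried through.
- Ring order: ring A, ring B and the galloyl ring are bought as arenes; ring C is the only ring made.

Key step: step 7

Remark on the chemistry: the sense of induction of the chiral acid in step 7 cannot be predicted with confidence. The catalyst enantiomer that gives the (2R,3S) adduct is chosen by trial.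

## Route

Step 1
Reactants: 1 3,4-bis(benzyloxy)benzaldehyde
Product: 2 4-ethynyl-1,2-bis(benzyloxy)benzene
Conditions: dimethyl (1-diazo-2-oxopropyl)phosphonate (1.2 equiv), K2CO3 (2 equiv), MeOH/THF, 0 °C to rt
Reagents that add atoms: dimethyl (1-diazo-2-oxopropyl)phosphonate, CC(=O)C(=[N+]=[N-])P(=O)(OC)OC (supplies the terminal alkyne carbon)
Why: Seyferth–Gilbert homologation with the in situ deacylated diazophosphonate converts the aryl aldehyde into the terminal alkyne under mild carbonate base that leaves the benzyl ethers untouched.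

Step 2
Reactants: 2 4-ethynyl-1,2-bis(benzyloxy)benzene
Product: 4 potassium (E)-{2-[3,4-bis(benzyloxy)phenyl]ethenyl}trifluoroborate, via alkenyl catechol boronate 3 (not isolated)
Conditions: catecholborane (1.2 equiv), THF, 70 °C; then KHF2 (sat. aq., 4 equiv), MeOH, rt
Reagents that add atoms: catecholborane, B1Oc2ccccc2O1 (boron; its catechol part stays in 3 only); potassium hydrogen difluoride, [K+].[F-].F (potassium and fluorine)
Why: Syn hydroboration of the terminal alkyne places boron on the terminal carbon and gives only the E alkenylboronate, which KHF2 converts into the bench-stable trifluoroborate.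

Step 3
Reactants: 4 potassium (E)-{2-[3,4-bis(benzyloxy)phenyl]ethenyl}trifluoroborate
Product: 5 (E)-2-[3,4-bis(benzyloxy)phenyl]ethenyl acetate
Conditions: AcOH (2 equiv), Cu(OAc)2 (10 mol%), DMAP (20 mol%), 4 Å MS, O2 (1 atm), CH2Cl2/MeCN, 40 °C
Reagents that add atoms: acetic acid, CC(=O)O
Why: Copper-catalysed oxidative C–O coupling of an alkenyltrifluoroborate with a carboxylic acid (Chan–Lam type) forms the enol ester at the alkenyl carbon with retention, so the E geometry from step 2 passes into 5.

Step 4
Reactants: 5 (E)-2-[3,4-bis(benzyloxy)phenyl]ethenyl acetate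
Product: 7 benzyl (E)-2-[3,4-bis(benzyloxy)phenyl]ethenyl carbonate, via potassium enolate 6 (not isolated)
Conditions: KOtBu (1.0 equiv), THF, −78 °C; then ClCO2Bn (1.2 equiv), −78 °C
Reagents that add atoms: benzyl chloroformate, O=C(Cl)OCc1ccccc1; potassium tert-butoxide, CC(C)(C)[O-].[K+] (supplies the potassium of 6 only)
Why: Alkoxide cleavage of the enol acetate releases the aldehyde enolate with unchanged geometry (no proton source for equilibration at −78 °C), and the hard chloroformate acylates it on oxygen to give the enol carbonate.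

Step 5
Reactants: 8 2,4,6-trihydroxybenzaldehyde; 9 3,4,5-tris(benzyloxy)benzoic acid
Product: 11 4-formyl-3,5-dihydroxyphenyl 3,4,5-tris(benzyloxy)benzoate, via acid chloride 10 (not isolated)
Conditions: 9, (COCl)2, DMF (cat.), CH2Cl2, 0 °C to rt, evaporate; then 8 (1.1 equiv), i-Pr2NEt (1.1 equiv), THF, −20 °C
Reagents that add atoms: oxalyl chloride, O=C(Cl)C(=O)Cl (supplies the chlorine of 10; none of its atoms remains in 11)
Why: Nucleophilic acyl substitution by the phenoxide of the 4-hydroxyl, which is the most acidic (para to the formyl group) and the only one not locked in a hydrogen bond to the formyl oxygen, should give the para ester selectively.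

Step 6
Reactants: 11 4-formyl-3,5-dihydroxyphenyl 3,4,5-tris(benzyloxy)benzoate
Product: 12 3,5-dihydroxy-4-(hydroxymethyl)phenyl 3,4,5-tris(benzyloxy)benzoate
Conditions: NaBH4 (1.0 equiv), THF/i-PrOH, −20 °C, 20 min; pH 6 phosphate buffer; used without storage
Reagents that add atoms: none
Why: Borohydride reduction of the aldehyde is much faster than attack on the aryl ester at low temperature, and the short reaction time with a buffered quench limits loss of the benzylic oxygen.

Step 7
Reactants: 12 3,5-dihydroxy-4-(hydroxymethyl)phenyl 3,4,5-tris(benzyloxy)benzoate; 7 benzyl (E)-2-[3,4-bis(benzyloxy)phenyl]ethenyl carbonate (2 equiv)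
Product: 14 (2R,3S)-2-[3,4-bis(benzyloxy)phenyl]-3-{[(benzyloxy)carbonyl]oxy}-5-hydroxy-3,4-dihydro-2H-chromen-7-yl 3,4,5-tris(benzyloxy)benzoate, via ortho-quinone methide 13 (not isolated)
Conditions: 3,3'-bis(2,4,6-triisopropylphenyl)-1,1'-binaphthyl-2,2'-diyl N-triflylphosphoramide (10 mol%, enantiomer giving (2R,3S)-14), 5 Å MS, CH2Cl2/toluene, −40 °C, 12 added over 6 h
Reagents that add atoms: none
Why: Proposed new method: the strong chiral acid ionises the benzylic C–OH of 12, flanked by two ortho hydroxyls, with loss of water to the ortho-quinone methide 13 held as a hydrogen-bonded ion pair with the chiral phosphoramidate, and the 1-oxadiene O1=C8a–C4a=C4 of 13 adds the C=C of 7 in an asynchronous inverse-electron-demand oxa-Diels–Alder reaction in which the C4–C3 bond runs ahead of the O1–C2 bond. The closest known reaction type is the chiral N-triflylphosphoramide-catalysed [4+2] cycloaddition of ortho-quinone methides from ortho-hydroxybenzyl alcohols with styrenes, in which the acid activates only the electrophile; it is extended here to a methide with no substituent on the methylene carbon and to a 1,2-disubstituted enol carbonate. Ring C is closed as a six-membered ring in the [4+2] mode (in the stepwise limit, by capture of the C2 benzylic cation by the phenol oxygen). The 2,3-trans relation of C2 and C3 follows from the E geometry of 7, transferred suprafacially (and also preferred in a stepwise closure, with both substituents equatorial), while the absolute configuration of both centres is set by the chiral anion, which covers one face of the planar cation so that 7 is attacked on one enantiotopic face. The regioselectivity needed is secured by ring B, whose 4'-benzyloxy group para to C2 stabilises positive charge at C2 far better than the acylated carbonate oxygen could at C3, so C3 is the nucleophilic terminus; because the two ortho hydroxyls of 12 are equivalent, closure by either gives 14 and leaves the other as the free 5-hydroxyl. Chemoselectivity over Friedel–Crafts capture of 13 by ring A of 12 or 14 is sought by slow addition of 12 to excess 7 at low temperature, with the molecular sieves taking up the water released.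

Step 8
Reactants: 14 (2R,3S)-2-[3,4-bis(benzyloxy)phenyl]-3-{[(benzyloxy)carbonyl]oxy}-5-hydroxy-3,4-dihydro-2H-chromen-7-yl 3,4,5-tris(benzyloxy)benzoate
Product: 15 (2R,3S)-2-(3,4-dihydroxyphenyl)-3,5-dihydroxy-3,4-dihydro-2H-chromen-7-yl 3,4,5-trihydroxybenzoate
Conditions: H2 (1 atm), Pd(OH)2/C, THF/EtOAc, rt, stopped at the calculated uptake
Reagents that add atoms: none
Why: Catalytic hydrogenolysis cleaves the five benzyl ethers and the benzyl carbonate (which then loses CO2 to free the 3-hydroxyl) under neutral conditions that leave the aryl gallate ester and both stereocentres untouched.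

## Compound list

1 | 3,4-bis(benzyloxy)benzaldehyde | O=Cc1ccc(OCc2ccccc2)c(OCc2ccccc2)c1 | starting material
2 | 4-ethynyl-1,2-bis(benzyloxy)benzene | C#Cc1ccc(OCc2ccccc2)c(OCc2ccccc2)c1 | intermediate
3 | 2-{(E)-2-[3,4-bis(benzyloxy)phenyl]ethenyl}-1,3,2-benzodioxaborole | B1(/C=C/c2ccc(OCc3ccccc3)c(OCc3ccccc3)c2)Oc2ccccc2O1 | intermediate (not isolated)
4 | potassium (E)-{2-[3,4-bis(benzyloxy)phenyl]ethenyl}trifluoroborate | [K+].F[B-](F)(F)/C=C/c1ccc(OCc2ccccc2)c(OCc2ccccc2)c1 | intermediate
5 | (E)-2-[3,4-bis(benzyloxy)phenyl]ethenyl acetate | CC(=O)O/C=C/c1ccc(OCc2ccccc2)c(OCc2ccccc2)c1 | intermediate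
6 | potassium (E)-2-[3,4-bis(benzyloxy)phenyl]ethenolate | [K+].[O-]/C=C/c1ccc(OCc2ccccc2)c(OCc2ccccc2)c1 | intermediate (not isolated)
7 | benzyl (E)-2-[3,4-bis(benzyloxy)phenyl]ethenyl carbonate | O=C(OCc1ccccc1)O/C=C/c1ccc(OCc2ccccc2)c(OCc2ccccc2)c1 | intermediate
8 | 2,4,6-trihydroxybenzaldehyde | O=Cc1c(O)cc(O)cc1O | starting material
9 | 3,4,5-tris(benzyloxy)benzoic acid | OC(=O)c1cc(OCc2ccccc2)c(OCc2ccccc2)c(OCc2ccccc2)c1 | starting material
10 | 3,4,5-tris(benzyloxy)benzoyl chloride | ClC(=O)c1cc(OCc2ccccc2)c(OCc2ccccc2)c(OCc2ccccc2)c1 | intermediate (not isolated)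
11 | 4-formyl-3,5-dihydroxyphenyl 3,4,5-tris(benzyloxy)benzoate | O=Cc1c(O)cc(OC(=O)c2cc(OCc3ccccc3)c(OCc3ccccc3)c(OCc3ccccc3)c2)cc1O | intermediate
12 | 3,5-dihydroxy-4-(hydroxymethyl)phenyl 3,4,5-tris(benzyloxy)benzoate | OCc1c(O)cc(OC(=O)c2cc(OCc3ccccc3)c(OCc3ccccc3)c(OCc3ccccc3)c2)cc1O | intermediate
13 | 5-hydroxy-4-methylidene-3-oxocyclohexa-1,5-dien-1-yl 3,4,5-tris(benzyloxy)benzoate (ortho-quinone methide) | C=C1C(=O)C=C(OC(=O)c2cc(OCc3ccccc3)c(OCc3ccccc3)c(OCc3ccccc3)c2)C=C1O | intermediate (not isolated)
14 | (2R,3S)-2-[3,4-bis(benzyloxy)phenyl]-3-{[(benzyloxy)carbonyl]oxy}-5-hydroxy-3,4-dihydro-2H-chromen-7-yl 3,4,5-tris(benzyloxy)benzoate | O=C(Oc1cc(O)c2c(c1)O[C@H](c1ccc(OCc3ccccc3)c(OCc3ccccc3)c1)[C@@H](OC(=O)OCc1ccccc1)C2)c1cc(OCc2ccccc2)c(OCc2ccccc2)c(OCc2ccccc2)c1 | intermediate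
15 | (2R,3S)-2-(3,4-dihydroxyphenyl)-3,5-dihydroxy-3,4-dihydro-2H-chromen-7-yl 3,4,5-trihydroxybenzoate | O=C(Oc1cc(O)c2c(c1)O[C@H](c1ccc(O)c(O)c1)[C@@H](O)C2)c1cc(O)c(O)c(O)c1 | target

## Step count and risks

Total step count: 8. Longest linear sequence: 6 steps (steps 1, 2, 3, 4, 7, 8); ring A is prepared in a two-step branch (steps 5, 6).

**Step 7** (bears the label "Proposed new method:"). What may go wrong: the chiral ion pair discriminates the two faces poorly, or the enol carbonate is too weak a 2π partner and the quinone methide is consumed by phenolic rings instead. The fallback uses known reaction types only and sets out from 12 and alkyne 2. FeCl3 (10 mol%) in CH2Cl2 at 0 °C should join them by the known benzylation–cyclisation ([4+2]) of ortho-hydroxybenzyl alcohols with arylacetylenes. This gives the achiral flav-2-ene 2-[3,4-bis(benzyloxy)phenyl]-5-hydroxy-4H-chromen-7-yl 3,4,5-tris(benzyloxy)benzoate F1, with the same two bonds formed but no stereocentre yet. Asymmetric hydroboration of its C2=C3 enol ether with monoisopinocampheylborane made from (+)-α-pinene follows (boron to C3, hydrogen to C2 on the same face; the reagent antipode is assigned by analogy with 1-arylcycloalkenes and would need confirming). Oxidation with NaBO3·4H2O should then give the 2,3-trans alcohol (2R,3S)-2-[3,4-bis(benzyloxy)phenyl]-3,5-dihydroxy-3,4-dihydro-2H-chromen-7-yl 3,4,5-tris(benzyloxy)benzoate F2. Hydrogenolysis of F2 under the conditions of step 8 comes back to the route at 15.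

**Step 6.** What may go wrong: the phenoxide–borate intermediate expels the benzylic oxygen in the flask, which leads to over-reduction to the methyl compound or to self-condensation, and alkoxide attacks the aryl ester. The fallback sets out from 11. Both phenols are masked first (TBSCl, imidazole, DMF) to give 4-formyl-3,5-bis(tert-butyldimethylsilyloxy)phenyl 3,4,5-tris(benzyloxy)benzoate F3. Reduction with NaBH4 (THF/EtOH, 0 °C) should give 3,5-bis(tert-butyldimethylsilyloxy)-4-(hydroxymethyl)phenyl 3,4,5-tris(benzyloxy)benzoate F4; with no phenoxide present no quinone methide can form, and a silyl shift to the benzylic oxygen would do no harm. Unmasking with Et3N·3HF in THF at −20 °C directly before use comes back to the route at 12.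

**Step 4.** What may go wrong: the enolate loses its geometry by proton exchange before it is trapped, or it is acylated on carbon. The fallback sets out from 4. The carbon–boron bond is oxidised (NaBO3·4H2O, THF/H2O) to [3,4-bis(benzyloxy)phenyl]acetaldehyde F5. Treatment with ClCO2Bn, Et3N and DMAP (cat.) in CH2Cl2 should give the enol carbonate as a mixture of 7 and its Z isomer, benzyl (Z)-2-[3,4-bis(benzyloxy)phenyl]ethenyl carbonate F6. Equilibration with catalytic PhSSPh under light should move the mixture toward the more stable E isomer, which is crystallised. Geometry then rests on thermodynamic control instead of stereospecific transfer, and the sequence comes back to the route at 7.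

Further compounds
F1 | step 7 | 2-[3,4-bis(benzyloxy)phenyl]-5-hydroxy-4H-chromen-7-yl 3,4,5-tris(benzyloxy)benzoate | O=C(Oc1cc(O)c2c(c1)OC(c1ccc(OCc3ccccc3)c(OCc3ccccc3)c1)=CC2)c1cc(OCc2ccccc2)c(OCc2ccccc2)c(OCc2ccccc2)c1
F2 | step 7 | (2R,3S)-2-[3,4-bis(benzyloxy)phenyl]-3,5-dihydroxy-3,4-dihydro-2H-chromen-7-yl 3,4,5-tris(benzyloxy)benzoate | O=C(Oc1cc(O)c2c(c1)O[C@H](c1ccc(OCc3ccccc3)c(OCc3ccccc3)c1)[C@@H](O)C2)c1cc(OCc2ccccc2)c(OCc2ccccc2)c(OCc2ccccc2)c1
F3 | step 6 | 4-formyl-3,5-bis(tert-butyldimethylsilyloxy)phenyl 3,4,5-tris(benzyloxy)benzoate | O=Cc1c(O[Si](C)(C)C(C)(C)C)cc(OC(=O)c2cc(OCc3ccccc3)c(OCc3ccccc3)c(OCc3ccccc3)c2)cc1O[Si](C)(C)C(C)(C)C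
F4 | step 6 | 3,5-bis(tert-butyldimethylsilyloxy)-4-(hydroxymethyl)phenyl 3,4,5-tris(benzyloxy)benzoate | OCc1c(O[Si](C)(C)C(C)(C)C)cc(OC(=O)c2cc(OCc3ccccc3)c(OCc3ccccc3)c(OCc3ccccc3)c2)cc1O[Si](C)(C)C(C)(C)C
F5 | step 4 | [3,4-bis(benzyloxy)phenyl]acetaldehyde | O=CCc1ccc(OCc2ccccc2)c(OCc2ccccc2)c1
F6 | step 4 | benzyl (Z)-2-[3,4-bis(benzyloxy)phenyl]ethenyl carbonate | O=C(OCc1ccccc1)O/C=C\c1ccc(OCc2ccccc2)c(OCc2ccccc2)c1
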